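Z, J, D, X, E and L add up to the charge at every moment: each step turns one molecule into one molecule, and the flask is closed. So I asked what share of that fixed total each form holds, and what fraction of it is left.

Z 0.81 M; time 2.0 h

    J ⇌ D (K1 = 4.9, k1 = 0.043 /min)
    D ⇌ X (K2 = 0.52, k2 = 0.019 /min)
    X ⇌ E (K3 = 0.40, k3 = 0.022 /min)
    E ⇌ J (k4 = 0.047 /min)
    Z ⇌ J, rate k5*(cs5 - [J]) while solid is left; crystals form when [J] > cs5 (cs5 = 0.20 M, k5 = 1.6 /min)
    J → L (k6 = 1.2 × 10⁻⁴ /min)

- given per volume of solution although it is solid: Z
- at the start none of Z is in solution
- what has only dissolved of Z counts as not reacted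
- run time (flask): 2.0 h

1. how much D there is at 2.0 h, in percent of the Z charged
2. how much X there is at 2.0 h, in percent of the Z charged
3. amount of D if the flask were left three thousand times as long, in percent of the Z charged

J, D, X and E form a ring. When each of its steps is balanced, D = K1·J, X = K2·D and E = K3·X. Counting J as one part, the ring holds S parts:

S = 1 + 4.9 + 2.55 + 1.02 = 9.47

I called w the balanced share, the part of the dissolved pool that stands as D:

w = K1/S = 51.8%

While solid remains, J stays near the solubility cs5, and a balanced ring would then hold 1.89 M. That is more than the charge, so the ring can take up the solid. J at cs5 leaves by step one and by the E to J step run backward, with constant 0.0479 /min. Without any return flow, the charge above cs5 would pass in 33.6 min. The relaxation half-life of J and D, 0.223 h, is the longest in the ring. I took the ring as balanced at 2.0 h, since that time is longer than both.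

The pool drains through J, which is one part in S, so the fraction left is f:

f = exp(−k6·t/S), with k6/S = 1.27 × 10⁻⁵ /min

At 120 min, f = 99.8%, so D = w·f = 51.7% and X = K2·D = 26.9%.

At 3.60 × 10⁵ min, f = 1.04%, so D = 0.539%.

The forecast gave 51% for D and 26.8% for X at the asked time, and 0.54% for D at the long time; its D at the asked time stands below my 51.7%. Its ground was that “the J/D/X/E ring relaxes to near its equilibrium split”.

The flask gave 51.3%, 26.9% and 0.542%. In this flask Z stood at 0% at 1.00 h, and D stood at 50.9% at 20.0 h.

The neighbour flask was charged with 1.4 M of Z, less than the 1.89 M of a balanced ring with J at cs5, and it held 8.05% as solid at 2.00 h. Applying w to the dissolved remainder gives 47.6% as D, but that flask gave 43.7%. Its X over D read 0.521, against K2 of 0.52. The same reckoning puts J at 9.71%, but J in that flask stood at 14.1%, which is 0.197 M.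

The rate constants were drawn at random within sensible limits, and the outcome is calculated.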